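The runs come from a simulation from invented constants, noise included.

The trap in a quick number for this flask was a straight line: you hoped the first hour's pace would run on to 4.0 h, so I tested that against the curve.

| flask | starting material | reagent in the second phase | protic impurity | remark | time | volume of the second phase over the first |
|---|---|---|---|---|---|---|
| Thursday's | 8 mM | 24 mM | 4.8 mM | run made earlier |  |  |
| Monday's | 32 mM | 24 mM | 4.8 mM | run made earlier |  |  |
| Saturday's | 16 mM | 24 mM | 7.2 mM | run made earlier |  |  |
| flask | 16 mM | 24.0 mM | 4.80 mM |  | 4.0 h | 1.0 |

| run | time / h | target / % | starting material / % |
|---|---|---|---|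
| Thursday's | 0.200 | 2 | 99 |
| Thursday's | 0.333 | 7 | 94 |
| Thursday's | 0.417 | 7 | 92 |
| Thursday's | 0.667 | 11 | 89 |
| Thursday's | 1.00 | 17 | 79 |
| Thursday's | 1.50 | 25 | 74 |
| Thursday's | 2.50 | 35 | 60 |
| Monday's | 0.200 | 4 | 101 |
| Monday's | 0.333 | 6 | 98 |
| Monday's | 0.417 | 6 | 94 |
| Monday's | 0.667 | 10 | 93 |
| Monday's | 1.00 | 14 | 84 |
| Monday's | 1.50 | 21 | 77 |
| Monday's | 2.50 | 23 | 71 |
| Saturday's | 0.500 | 11 | 90 |
| Saturday's | 1.00 | 17 | 81 |
| Saturday's | 1.33 | 18 | 81 |
| Saturday's | 2.00 | 25 | 75 |
| Saturday's | 2.50 | 28 | 71 |

(scatter of a reading: 2 percentage points)
- in the second phase: reagent in the second phase; everything else is in the first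
- charges count per volume of the first phase; a concentration in a rate is the amount of a species over the volume of its own phase; every rate counts per litre of the first phase
- reactions considered so far: reagent in the reaction phase + target -> over-reacted product; starting material + reagent in the reaction phase -> target; reagent in the reaction phase <-> reagent in the second phase; reagent in the reaction phase <-> dormant form; reagent in the reaction phase + protic impurity -> quenched reagent
- the earlier runs hold the two phases in the same ratio of volumes as the flask asked about
- south-west: doubling the transfer coefficient of the reagent in the second phase, all else as stated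
- east: doubling the amount of reagent in the second phase, all else as stated
* amount of target at 4.0 h, in percent of the starting material charged
* the change that raises the amount of target at 4.0 h, in percent of the starting material charged most ("none" if none brings more than 2 percentage points) (south-west / east / none)
* amount of target at 4.0 h, in percent of the starting material charged, after east

1. I replaced each curve by its mean pseudo-first-order constant: minus the logarithm of the fraction of the charge not yet target, divided by the time. To the last readings, Thursday's run gave 0.172 h⁻¹ and Monday's 0.105 h⁻¹.

2. The flask's charge lay midway between theirs on a logarithmic scale, so I took their geometric mean, the mean constant 0.134 h⁻¹. Saturday's run, with more protic impurity, stayed out.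

3. Held flat to 4.0 h, that mean put 41.5% of the charge in target.

4. Then I checked the error. Between the readings at 1.00 h and 2.50 h, the same averaging gave 0.110 h⁻¹, lower than the mean. Running that late value on gave an exponent of 0.500 and 39.3% target, which I committed to.

5. Doubling the exponent for east gave 63.2%. I expected south-west to add little: target was already forming at the first readings.

The forecast stood at 38%, east and 55%, the last lower than my 63.2% for east, with the words “The lag is short, so transfer is not the main limit”.

The flask gave 36.0% target; east was best, adding 19 percentage points against 1 point for south-west, and reached 55.0%.

    reagent in the reaction phase + target → over-reacted product (k = 0.243 M⁻¹ min⁻¹)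
    starting material + reagent in the reaction phase → target (k = 0.720 M⁻¹ min⁻¹)
    reagent in the reaction phase ⇌ reagent in the second phase, rate k3*([reagent in the reaction phase] - [reagent in the second phase]/K3) per volume of the first phase (partition coefficient = 0.570, kL = 0.0175 min⁻¹)
    reagent in the reaction phase ⇌ dormant form (K = 6.10, k = 0.0253 min⁻¹)
    reagent in the reaction phase + protic impurity → quenched reagent (k = 9.14 M⁻¹ min⁻¹)

The flask's mean constant came to 0.112 h⁻¹, lower than my 0.134 h⁻¹, so the curve kept bending after the last readings. Part of that bend came from the passing of reagent in the reaction phase into dormant form, both ways, acting together with the time given: without that step the flask gave 53.1% target against 36.0%, and left until 40.0 h with the step in place it gave 57.5%. The east flask had a mean of 0.200 h⁻¹, 1.79 times the flask's.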